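## The problem

Target 21 is a monocyclic oxolane (ring C: O1, C2, C3, C4, C5H2) that carries guaiacyl ring A at C2, the C9H2OH group at C3 and, at C4, the C7' ketone leading to syringyl ring B; nothing else links the two arenes, so the task is a 2,3,4-trisubstituted oxolane with three contiguous stereocentres (2S,3R,4S, each neighbouring pair trans) as one enantiomer. C4 lies α to the aryl ketone, can be equilibrated and rests trans to C3, so C3 can dictate C4; C2 and C3 have no such escape and must be set for good, C2 by an external chiral agent and C3 by C2. Equilibration at C4 is safest while O9 is still an ether, because a free C9 hydroxyl cis to the C7' carbonyl could hold the wrong epimer as a bicyclic hemiketal. The benzylic C2–O1 bond is activated by a para-oxygenated arene and will not stand strong acid or prolonged hydrogenolysis, the aryl ketone is reducible, and the two phenols are acidic and easily oxidised, so they must be masked through every enolate, azide and organolithium operation. Ring B cannot be attached by electrophilic acylation, because the position para to the oxygen of a 2,6-dimethoxyphenol is the one the methoxy groups do not activate; the C7'–aryl bond has to come from an aryl metal made from the 4-bromo compound. The feature that opens the chosen route is the C3–C4 bond: it joins the C3 stereocentre to a ring carbon whose only outside substituent, C7', is at the carboxyl oxidation level. That is the signature of a 1,2-shift in which a ring carbon moves from a carbonyl carbon to a neighbouring carbene carbon while the carbonyl carbon leaves the ring as a ketene, so ring C can be read as a 2-aryl-3-substituted oxan-4-one that has passed its carbonyl carbon to the side chain.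

## Retrosynthesis

Numbering: ring C as above. In the six-membered precursors oxane numbering applies (O1, C2 aryl, C3, C4 carbonyl, C5, C6); oxane C2, C3, C5 and C6 become C2, C3, C4 and C5 of ring C, and oxane C4 becomes C7'.

The three O–H bonds are cut first, tracing 21 to its tribenzyl ether 20. One group type then covers both phenols and O9, it reaches O9 together with the carbon that becomes C9, and it leaves under neutral conditions that give the ketone α-centre C4 nothing to respond to. The forward step must stop before the C2–O1 bond or the ketone is reduced.

Cutting the C7'–aryl bond of 20 gives the N-methoxy-N-methylamide 15 and aryllithium 18, which comes from bromide 17 and so from phenol 16. The neighbouring cut, C4–C7', would need an oxolan-3-yl anion β to the ring oxygen, and arene acylation is regiochemically wrong. Amide 15 carries no ring B and needs only a single clean addition, held at the stage of adduct 19 until the quench.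

Amide 15 is the methyl ester 14 after exchange at the acyl carbon. Nothing is simplified in the skeleton; the ester is the form in which the carboxyl carbon leaves the key step and in which C4 can be equilibrated by its own alkoxide.

The key cut undoes the ring contraction: the C3–C4 bond of 14 is broken and C3 is rejoined to the carboxyl carbon, which gives ketene 12 and then the six-membered diazo ketone 11. The alternative cuts at C2–C3 or C4–C5 would ask the ring-forming step to create stereocentres; this one moves the stereochemical work onto an oxanone, where a trans 2,3-pair is the easy outcome. Ester 14 has three stereocentres and 11 has two. The forward reaction must transfer C3 with retention and leave C4 to be equilibrated, through its epimer 13, to the trans ester.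

Exchanging the diazo group at oxane C5 of 11 for a trifluoroacetyl group gives the activated diketone 10, and cutting that acyl bond leaves the C4–C5 enolate 9. This enolate is exactly what hydride addition to C6 of enone 8 delivers, so the C–H bond at C6 is cut next. Making 9 by reduction and acylating it in the same flask is preferred to any deprotonation, because a base would have to choose between the C5 methylene and the C3 methine of a ketone that is β-alkoxy on both sides. The forward sequence needs a hydride that adds 1,4 only and an enolate that is acylated at carbon before it can equilibrate.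

Cutting the C3–C9 bond of 8 gives dihydropyranone 5 (through enolate 7) and the alkoxymethyl chloride 6. Alkylating at the enone stage is preferred to alkylating after the reduction, because 5 has a single sp3 α-carbon, so regiochemistry is not in question, and the C2 aryl group directs the electrophile trans.

Dihydropyranone 5 is cut at O1–C6 and C2–C3 into aldehyde 2 and siloxydiene 3, joined through aldol adduct 4; aldehyde 2 is the benzyl ether of 1. This is the only step that needs an external source of chirality, and it acts on the simplest possible substrate. The catalyst has to cope with an electron-rich aldehyde.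

## Roads not taken

Alternative 1: The cut is C2–C3 of ring C, made while a seven-membered ring shrinks. The 2-aryl-5-(1-arylvinyl)-4,5-dihydro-1,3-dioxepine A1 would come from an enantioselective Heck coupling (Pd(OAc)2, chiral bisphosphine) that installs the 1-arylvinyl group and leaves the double bond as an enol ether. Me3SiOTf would then ionise the acetal, and the enol ether carbon would attack the aryl-stabilised oxocarbenium carbon to give the oxolane-3-carbaldehyde A2.
- Merits: both arenes are in place before ring C exists, the route is convergent, and only aldehyde reduction, oxidative cleavage of the 1,1-disubstituted alkene to the C7' ketone and desilylation would remain.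
- Weak points: the cationic closure must set C2 and C3 at once relative to a single existing centre. With ring A as donor the oxocarbenium ion is long-lived and closure is probably reversible, so the 2,3-relationship is hard to predict. The aldehyde α-centre C3 is epimerisable. The absolute configuration rests on a Heck reaction with a hindered α-arylvinyl partner in which double-bond migration must stop exactly at the enol ether. The alkene must finally be cleaved beside two electron-rich arenes.
- Comparison: this road is shorter and more convergent than the chosen one, and that is conceded. The chosen plan sets against it that each stereocentre is fixed by a separate, well-understood element (catalyst for C2, trans alkylation for C3, equilibration for C4) and that its key step is stereochemically passive.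

Alternative 2: The cut is C4–C5. The open-chain α-diazo ketone A3 already holds ring B on C7' and has O1 as a methyl ether on C2. Dirhodium tetraacetamidate, Rh2(NHCOCH3)4, would generate the C4 carbenoid, which would insert into a C–H bond of the methoxy group through a five-membered transition state and give the triacetate A4; deacetylation would finish the synthesis.
- Merits: the complete skeleton and oxidation pattern appear in the key step, the C–H bond is activated by oxygen, and only one step follows.
- Weak points: the carbenoid carbon carries C3–H, and 1,2-hydride shift to an enone is the usual fate of α-alkyl α-diazo ketones. A methyl C–H bond is the least reactive insertion site. Electron-rich ring A lies at the same 1,5-distance and invites aromatic substitution, which carboxamidate ligands favour. A3 needs its two stereocentres from separate asymmetric chemistry. Its diazo group has to be placed on a tertiary α-carbon.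
- Comparison: on step count after the key step this road is better (one step against three on the main line and one on the side branch). The chosen plan also uses a diazo ketone, but in a ring that locks the s-cis geometry and channels it into the concerted shift, and its one conceivable hydride shift would only return route intermediate 8.

Alternative 3: The cuts are O1–C2 and C4–C5 together. Sn(OTf)2 would open the lactone-fused donor–acceptor cyclopropane A5 at the aryl-bearing carbon; formaldehyde A6 would add through oxygen there and through carbon to the malonate-type carbon, giving the cis-fused dioxabicyclooctanone A7.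
- Merits: two bonds and ring C form in one step, ring A is an excellent donor, and the lactone ties O9 to the C7' carbon and makes the relative configuration at C3 and the bridgehead certain.
- Weak points: with so good a donor the opening is ionised, so stereospecific inversion at C2 cannot be counted on and the aryl group must find the convex face by itself. An inversion pathway would in fact require the hindered endo-aryl epimer of A5. After the key step the bridgehead ester has to be removed and the lactone opened by exactly one equivalent of the ring B aryl metal. C4 then has to be turned from the cis arrangement imposed by the lactone to trans, with a free C9 hydroxyl ready to hold the cis ketone as a hemiketal. Monomeric A6 is awkward to dose.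
- Comparison: the key step is more constructive than a ring contraction that forms one bond, and the step count is comparable. The chosen plan sets against it that the C7' carbon arrives at the right oxidation level with nothing to excise, and that the C3/C4 relationship is settled by equilibrating an ether-protected ester.

Key step: step 5

Assumption: with the binaphthol–Ti(OiPr)4 catalyst of step 2 the (S)-ligand is taken to give (S)-5, the sense usual for additions of this catalyst type to aromatic aldehydes; should the first run show the opposite, the (R)-ligand is used and nothing else changes.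

## Route

Step 1
Reactants: 1 vanillin (4-hydroxy-3-methoxybenzaldehyde)
Product: 2 4-(benzyloxy)-3-methoxybenzaldehyde
Conditions: BnBr, K2CO3, DMF, rt
Reagents that add atoms: benzyl bromide, BrCc1ccccc1
Why: Williamson etherification of the phenoxide, the only acidic site; the aldehyde is inert to K2CO3 in DMF, and the benzyl ether then lasts through the enolate, hydride, azide and organolithium steps.

Step 2
Reactants: 2 4-(benzyloxy)-3-methoxybenzaldehyde; 3 (E)-1-methoxy-3-(trimethylsilyloxy)buta-1,3-diene
Product: 5 (S)-2-[4-(benzyloxy)-3-methoxyphenyl]-2,3-dihydro-4H-pyran-4-one, via silyl aldol adduct 4 (not isolated)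
Conditions: (S)-5,5',6,6',7,7',8,8'-octahydro-1,1'-bi-2-naphthol (22 mol%), Ti(OiPr)4 (20 mol%), 4 Å MS, toluene, 0 °C; then CF3CO2H (cat.), CH2Cl2, 0 °C
Reagents that add atoms: none
Why: Catalytic enantioselective hetero-Diels–Alder reaction of an aromatic aldehyde with a 1-alkoxy-3-siloxydiene, which with binaphthol–titanium catalysts runs as a Mukaiyama aldol addition to give 4 and is completed by acid-promoted cyclisation with loss of methanol and the silyl group. The C2 stereocentre is set by the catalyst, which blocks one face of the titanium-bound aldehyde; the (S)-ligand should give (S)-5.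

Step 3
Reactants: 5 (S)-2-[4-(benzyloxy)-3-methoxyphenyl]-2,3-dihydro-4H-pyran-4-one; 6 benzyl chloromethyl ether
Product: 8 (2S,3R)-2-[4-(benzyloxy)-3-methoxyphenyl]-3-[(benzyloxy)methyl]-2,3-dihydro-4H-pyran-4-one, via lithium enolate 7 (not isolated)
Conditions: LiN(i-Pr)2, THF, −78 °C; then 6, −78 → −40 °C
Reagents that add atoms: none
Why: Kinetic deprotonation at C3, the only sp3 α-carbon of the dihydropyranone, gives enolate 7, which is C-alkylated by the reactive chloromethyl ether (enolate alkoxymethylation). The electrophile should add to the face of 7 opposite the neighbouring C2 aryl group, setting C3 trans to C2 (3R); trans is also the thermodynamic arrangement.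

Step 4
Reactants: 8 (2S,3R)-2-[4-(benzyloxy)-3-methoxyphenyl]-3-[(benzyloxy)methyl]-2,3-dihydro-4H-pyran-4-one
Product: 11 (2S,3R)-2-[4-(benzyloxy)-3-methoxyphenyl]-3-[(benzyloxy)methyl]-5-diazooxan-4-one, via lithium enolate 9 (not isolated), via trifluoroacetyl ketone 10 (not isolated)
Conditions: LiBH(s-Bu)3 (1.05 equiv), THF, −78 °C; then CF3CO2CH2CF3, −78 °C; aq. HCl work-up, volatiles removed in vacuo; crude 10, MsN3, Et3N, H2O, MeCN, rt
Reagents that add atoms: methanesulfonyl azide, CS(=O)(=O)N=[N+]=[N-]; 2,2,2-trifluoroethyl trifluoroacetate, O=C(OCC(F)(F)F)C(F)(F)F (its trifluoroacetyl group reaches 10 only and is lost again)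
Why: Conjugate reduction of the β-alkoxy enone by the bulky trialkylborohydride delivers hydride to C6 and gives the C4–C5 lithium enolate 9 with no choice of site, and trapping 9 in the same flask with the trifluoroacetate ester (Claisen-type C-acylation of a regiodefined enolate) gives the activated diketone 10. Detrifluoroacetylative diazo transfer then passes a diazo group from the sulfonyl azide to C5 while the trifluoroacetyl group leaves as its N-sulfonyl amide. No stereocentre is formed, C3 is never enolised, and the ring is never exposed to alkoxide, which matters because the ketone is β-alkoxy on both sides.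

Step 5
Reactants: 11 (2S,3R)-2-[4-(benzyloxy)-3-methoxyphenyl]-3-[(benzyloxy)methyl]-5-diazooxan-4-one
Product: 14 methyl (3S,4R,5S)-5-[4-(benzyloxy)-3-methoxyphenyl]-4-[(benzyloxy)methyl]oxolane-3-carboxylate, via ketene 12 (not isolated), via cis ester 13 (not isolated)
Conditions: hν (365 nm, Pyrex), MeOH, 0 °C; then NaOMe (0.3 equiv), MeOH, 40 °C
Reagents that add atoms: methanol, CO
Why: Direct irradiation of 11 at its long-wavelength band expels N2 while the oxane C3–C4 bond shifts to the diazo carbon C5, because the ring locks the diazo and carbonyl groups s-cis, the geometry in which nitrogen loss and migration are concerted; the result is ketene 12, in which the former carbonyl carbon has left the ring. Methanol adds to 12 to give the ester as a kinetic mixture of 13 and 14 (protonation anti to the benzyloxymethyl group should favour 13), and catalytic NaOMe then equilibrates the ester α-carbon to the trans isomer 14. The closest known reaction type is the photochemical Wolff ring contraction of 2-diazocycloalkanones to cycloalkanecarboxylates in alcohols. Ring C is closed not by joining chain ends but by a 1,2-shift within the ring: the six-membered ring contracts to five by forming C3–C4 (ring C numbering) and expelling the carbonyl carbon as the exocyclic C7' ester carbon. C3 migrates with retention, so the C2 and C3 stereocentres of 11 appear unchanged in 14. The one new stereocentre, C4, is set under thermodynamic control by C3, the ester preferring to lie trans to the neighbouring benzyloxymethyl group; enolisation can expel neither the ring oxygen (that would be the reverse of a 5-endo-trig closure) nor the benzyloxy group (γ to the ester). The step needs the shift to beat carbene chemistry (O–H insertion into methanol, 1,2-hydride shift from C6), which the s-cis lock and the absence of metal catalyst or sensitiser should secure, and there is no regiochemical choice since C3 is the only other substituent on the carbonyl carbon. Light of this wavelength is not absorbed by the benzyl ethers or the arenes.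

Step 6
Reactants: 14 methyl (3S,4R,5S)-5-[4-(benzyloxy)-3-methoxyphenyl]-4-[(benzyloxy)methyl]oxolane-3-carboxylate
Product: 15 (3S,4R,5S)-5-[4-(benzyloxy)-3-methoxyphenyl]-4-[(benzyloxy)methyl]-N-methoxy-N-methyloxolane-3-carboxamide
Conditions: MeNHOMe·HCl, i-PrMgCl, THF, −20 → 0 °C
Reagents that add atoms: N,O-dimethylhydroxylamine hydrochloride, CNOC.Cl
Why: Direct aminolysis of the methyl ester by the chloromagnesium amide made in the flask (N-methoxy-N-methylamide synthesis from esters); the product is inert to excess reagent. Any base-mediated exchange at the α-carbon can only favour the trans arrangement already present.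

Step 7
Reactants: 16 4-bromo-2,6-dimethoxyphenol
Product: 17 2-(benzyloxy)-5-bromo-1,3-dimethoxybenzene
Conditions: BnBr, K2CO3, DMF, rt
Reagents that add atoms: benzyl bromide, BrCc1ccccc1
Why: Williamson etherification; the benzyl ether keeps the phenol out of the organolithium chemistry of step 8 and leaves with the other two in step 9.

Step 8
Reactants: 17 2-(benzyloxy)-5-bromo-1,3-dimethoxybenzene; 15 (3S,4R,5S)-5-[4-(benzyloxy)-3-methoxyphenyl]-4-[(benzyloxy)methyl]-N-methoxy-N-methyloxolane-3-carboxamide
Product: 20 [(3S,4R,5S)-5-[4-(benzyloxy)-3-methoxyphenyl]-4-[(benzyloxy)methyl]oxolan-3-yl][4-(benzyloxy)-3,5-dimethoxyphenyl]methanone, via aryllithium 18 (not isolated), via tetrahedral lithium adduct 19 (not isolated)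
Conditions: 17, n-BuLi, THF, −78 °C; then 15, −78 → −40 °C; aq. NH4Cl
Reagents that add atoms: none
Why: Bromine–lithium exchange gives 18, which adds once to the N-methoxy-N-methylamide because the N,O-chelated adduct 19 holds until the quench (Weinreb ketone synthesis). The ring stereocentres are untouched: 19 cannot enolise, and the ketone appears only on mild aqueous work-up.

Step 9
Reactants: 20 [(3S,4R,5S)-5-[4-(benzyloxy)-3-methoxyphenyl]-4-[(benzyloxy)methyl]oxolan-3-yl][4-(benzyloxy)-3,5-dimethoxyphenyl]methanone
Product: 21 [(3S,4R,5S)-5-(4-hydroxy-3-methoxyphenyl)-4-(hydroxymethyl)oxolan-3-yl](4-hydroxy-3,5-dimethoxyphenyl)methanone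
Conditions: H2 (1 atm), 10% Pd/C, EtOAc–EtOH, rt
Reagents that add atoms: none
Why: Catalytic hydrogenolysis of the two aryl benzyl ethers and the primary alkyl benzyl ether; under neutral conditions at 1 atm the electron-rich aryl ketone and the ring C2–O1 bond should be reduced much more slowly, so the reaction is stopped once the third benzyl group has gone. No stereocentre is affected, and C4 is never exposed to base with O9 free.

## Compound list

1 | vanillin (4-hydroxy-3-methoxybenzaldehyde) | COc1cc(C=O)ccc1O | starting material
2 | 4-(benzyloxy)-3-methoxybenzaldehyde | COc1cc(C=O)ccc1OCc1ccccc1 | intermediate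
3 | (E)-1-methoxy-3-(trimethylsilyloxy)buta-1,3-diene | CO/C=C/C(=C)O[Si](C)(C)C | starting material
4 | (S,E)-5-[4-(benzyloxy)-3-methoxyphenyl]-1-methoxy-5-(trimethylsilyloxy)pent-1-en-3-one | COc1cc([C@H](CC(=O)/C=C/OC)O[Si](C)(C)C)ccc1OCc1ccccc1 | intermediate (not isolated)
5 | (S)-2-[4-(benzyloxy)-3-methoxyphenyl]-2,3-dihydro-4H-pyran-4-one | COc1cc([C@H]2OC=CC(=O)C2)ccc1OCc1ccccc1 | intermediate
6 | benzyl chloromethyl ether | ClCOCc1ccccc1 | starting material
7 | lithium (S)-2-[4-(benzyloxy)-3-methoxyphenyl]-2H-pyran-4-olate (C3–C4 enolate of 5) | COc1cc([C@H]2OC=CC(O[Li])=C2)ccc1OCc1ccccc1 | intermediate (not isolated)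
8 | (2S,3R)-2-[4-(benzyloxy)-3-methoxyphenyl]-3-[(benzyloxy)methyl]-2,3-dihydro-4H-pyran-4-one (2,3-trans) | COc1cc([C@H]2OC=CC(=O)[C@@H]2COCc2ccccc2)ccc1OCc1ccccc1 | intermediate
9 | lithium (5R,6S)-6-[4-(benzyloxy)-3-methoxyphenyl]-5-[(benzyloxy)methyl]-5,6-dihydro-2H-pyran-4-olate (C4–C5 enolate from hydride addition to C6 of 8) | COc1cc([C@H]2OCC=C(O[Li])[C@@H]2COCc2ccccc2)ccc1OCc1ccccc1 | intermediate (not isolated)
10 | (2S,3R)-2-[4-(benzyloxy)-3-methoxyphenyl]-3-[(benzyloxy)methyl]-5-(trifluoroacetyl)oxan-4-one, drawn as its ring enol | COc1cc([C@H]2OCC(C(=O)C(F)(F)F)=C(O)[C@@H]2COCc2ccccc2)ccc1OCc1ccccc1 | intermediate (not isolated)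
11 | (2S,3R)-2-[4-(benzyloxy)-3-methoxyphenyl]-3-[(benzyloxy)methyl]-5-diazooxan-4-one | COc1cc([C@H]2OCC(=[N+]=[N-])C(=O)[C@@H]2COCc2ccccc2)ccc1OCc1ccccc1 | intermediate
12 | [(4R,5S)-5-[4-(benzyloxy)-3-methoxyphenyl]-4-[(benzyloxy)methyl]oxolan-3-ylidene]methanone (ketene) | COc1cc([C@H]2OCC(=C=O)[C@@H]2COCc2ccccc2)ccc1OCc1ccccc1 | intermediate (not isolated)
13 | methyl (3R,4R,5S)-5-[4-(benzyloxy)-3-methoxyphenyl]-4-[(benzyloxy)methyl]oxolane-3-carboxylate (3,4-cis epimer of 14) | COc1cc([C@H]2OC[C@H](C(=O)OC)[C@@H]2COCc2ccccc2)ccc1OCc1ccccc1 | intermediate (not isolated)
14 | methyl (3S,4R,5S)-5-[4-(benzyloxy)-3-methoxyphenyl]-4-[(benzyloxy)methyl]oxolane-3-carboxylate (all-trans) | COc1cc([C@H]2OC[C@@H](C(=O)OC)[C@@H]2COCc2ccccc2)ccc1OCc1ccccc1 | intermediate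
15 | (3S,4R,5S)-5-[4-(benzyloxy)-3-methoxyphenyl]-4-[(benzyloxy)methyl]-N-methoxy-N-methyloxolane-3-carboxamide | COc1cc([C@H]2OC[C@@H](C(=O)N(C)OC)[C@@H]2COCc2ccccc2)ccc1OCc1ccccc1 | intermediate
16 | 4-bromo-2,6-dimethoxyphenol | COc1cc(Br)cc(OC)c1O | starting material
17 | 2-(benzyloxy)-5-bromo-1,3-dimethoxybenzene | COc1cc(Br)cc(OC)c1OCc1ccccc1 | intermediate
18 | [4-(benzyloxy)-3,5-dimethoxyphenyl]lithium | COc1cc([Li])cc(OC)c1OCc1ccccc1 | intermediate (not isolated)
19 | lithium alkoxide of the aryl(N-methoxy-N-methylamino)carbinol from 15 and 18 (carbinol carbon not a controlled centre, lost on collapse) | COc1cc([C@H]2OC[C@@H](C(O[Li])(N(C)OC)c3cc(OC)c(OCc4ccccc4)c(OC)c3)[C@@H]2COCc2ccccc2)ccc1OCc1ccccc1 | intermediate (not isolated)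
20 | [(3S,4R,5S)-5-[4-(benzyloxy)-3-methoxyphenyl]-4-[(benzyloxy)methyl]oxolan-3-yl][4-(benzyloxy)-3,5-dimethoxyphenyl]methanone | COc1cc([C@H]2OC[C@@H](C(=O)c3cc(OC)c(OCc4ccccc4)c(OC)c3)[C@@H]2COCc2ccccc2)ccc1OCc1ccccc1 | intermediate
21 | [(3S,4R,5S)-5-(4-hydroxy-3-methoxyphenyl)-4-(hydroxymethyl)oxolan-3-yl](4-hydroxy-3,5-dimethoxyphenyl)methanone | COc1cc([C@H]2OC[C@@H](C(=O)c3cc(OC)c(O)c(OC)c3)[C@@H]2CO)ccc1O | target

## Step count and risks

Total step count: 9. Longest linear sequence: 8 (steps 1–6, 8, 9); step 7 is the one-step side branch.

Step 5 (key step). The most likely failure is diversion of the excited diazo ketone into carbene pathways: insertion into the O–H bond of methanol, or a 1,2-hydride shift from the oxygen-activated C6 methylene, which would regenerate enone 8. Equilibration at C4 may also stop short of completion, so some 13 would need separation and recycling through NaOMe. Fallback: an oxidative ring contraction that needs neither diazo compound nor light, setting out from enone 8. Conjugate reduction with LiBH(s-Bu)3 as in step 4, but with an aqueous NH4Cl quench in place of the acylating ester, gives (2S,3R)-2-[4-(benzyloxy)-3-methoxyphenyl]-3-[(benzyloxy)methyl]oxan-4-one F1. With the trivalent iodine reagent PhI(OAc)2, H2SO4 and HC(OMe)3 in MeOH, F1 should form its dimethyl ketal (2S,3R)-2-[4-(benzyloxy)-3-methoxyphenyl]-3-[(benzyloxy)methyl]-4,4-dimethoxyoxane F2 and from it the enol ether (2S,3R)-2-[4-(benzyloxy)-3-methoxyphenyl]-3-[(benzyloxy)methyl]-4-methoxy-3,6-dihydro-2H-pyran F3, with the double bond toward the unsubstituted C5. The iodine reagent adds at C5, C3 migrates from C4 to C5 as iodobenzene leaves, and the resulting ortho ester gives the same mixture of 13 and 14, which NaOMe converts to 14, where the route is rejoined. The fallback depends on enol ether formation toward C5 and on the C2–O1 bond surviving the acid.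

Step 2. The electron-rich aldehyde binds the titanium centre weakly, so slow turnover and an uncatalysed background reaction may erode the enantiomeric purity. Fallback: a reagent-controlled boron aldol from 2. The enol borinate made from 4-methoxybut-3-en-2-one with the appropriate antipode of (Ipc)2BCl and i-Pr2NEt adds to 2 to give (S,E)-5-[4-(benzyloxy)-3-methoxyphenyl]-5-hydroxy-1-methoxypent-1-en-3-one F4, and CF3CO2H closes it with loss of methanol to 5, where the route is rejoined.

Step 3. The ambident dienolate may be alkylated on oxygen, proton exchange between 7 and 8 may lead to double alkylation, the 2H-pyranolate may open by expulsion of the ring oxygen from C2, or 8 may lose benzyloxide by β-elimination in the basic medium. Fallback: a non-basic alkylation from 5. Trapping of 7 with Me3SiCl gives {[(S)-2-[4-(benzyloxy)-3-methoxyphenyl]-2H-pyran-4-yl]oxy}trimethylsilane F5, which is alkylated at carbon by 6 with catalytic ZnBr2 in CH2Cl2 (Lewis acid alkylation of a silyl enol ether with an ionisable halide), returning to the route at 8.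

Step 4. Enolate 9 is formed beside tri-sec-butylborane, so acylation may be sluggish or go to oxygen, residual hydride may consume the trifluoroacetate ester, 9 may open by β-elimination of the ring oxygen if warmed, and borane carried forward may interfere with the azide. Fallback: separation of the reduction from the acylation through an isolable enol derivative, setting out from enone 8. Reduction with LiBH(s-Bu)3 followed by Me3SiCl and Et3N at −78 °C gives {[(5R,6S)-6-[4-(benzyloxy)-3-methoxyphenyl]-5-[(benzyloxy)methyl]-5,6-dihydro-2H-pyran-4-yl]oxy}trimethylsilane F6, which is freed from the borane under vacuum and by rapid filtration. MeLi in THF then cleaves the Si–O bond and regenerates 9 as a borane-free and hydride-free lithium enolate, where the route is rejoined for acylation and diazo transfer.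

Step 9. Over-reduction may occur before the slow aliphatic benzyl ether is cleaved: hydrogenolysis of the ring C2–O1 bond, made more labile once the para hydroxyl is free, or reduction of the aryl ketone. Fallback: non-reductive debenzylation from 20 with BCl3 and pentamethylbenzene as benzyl cation scavenger in CH2Cl2 at −78 °C, giving 21 directly. No new compound arises.

## Further compounds

F1 | step 5 | (2S,3R)-2-[4-(benzyloxy)-3-methoxyphenyl]-3-[(benzyloxy)methyl]oxan-4-one | COc1cc([C@H]2OCCC(=O)[C@@H]2COCc2ccccc2)ccc1OCc1ccccc1
F2 | step 5 | (2S,3R)-2-[4-(benzyloxy)-3-methoxyphenyl]-3-[(benzyloxy)methyl]-4,4-dimethoxyoxane | COc1cc([C@H]2OCCC(OC)(OC)[C@@H]2COCc2ccccc2)ccc1OCc1ccccc1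
F3 | step 5 | (2S,3R)-2-[4-(benzyloxy)-3-methoxyphenyl]-3-[(benzyloxy)methyl]-4-methoxy-3,6-dihydro-2H-pyran | COc1cc([C@H]2OCC=C(OC)[C@@H]2COCc2ccccc2)ccc1OCc1ccccc1
F4 | step 2 | (S,E)-5-[4-(benzyloxy)-3-methoxyphenyl]-5-hydroxy-1-methoxypent-1-en-3-one | COc1cc([C@H](CC(=O)/C=C/OC)O)ccc1OCc1ccccc1
F5 | step 3 | {[(S)-2-[4-(benzyloxy)-3-methoxyphenyl]-2H-pyran-4-yl]oxy}trimethylsilane | COc1cc([C@H]2OC=CC(O[Si](C)(C)C)=C2)ccc1OCc1ccccc1
F6 | step 4 | {[(5R,6S)-6-[4-(benzyloxy)-3-methoxyphenyl]-5-[(benzyloxy)methyl]-5,6-dihydro-2H-pyran-4-yl]oxy}trimethylsilane | COc1cc([C@H]2OCC=C(O[Si](C)(C)C)[C@@H]2COCc2ccccc2)ccc1OCc1ccccc1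
F0 | step 9 | none | none
A1 | alternative 1 | 2-[4-(tert-butyldimethylsilyloxy)-3-methoxyphenyl]-5-{1-[4-(tert-butyldimethylsilyloxy)-3,5-dimethoxyphenyl]vinyl}-4,5-dihydro-1,3-dioxepine (C5 as drawn, either acetal epimer) | COc1cc(C2OC[C@@H](C(=C)c3cc(OC)c(O[Si](C)(C)C(C)(C)C)c(OC)c3)C=CO2)ccc1O[Si](C)(C)C(C)(C)C
A2 | alternative 1 | all-trans 2-[4-(tert-butyldimethylsilyloxy)-3-methoxyphenyl]-4-{1-[4-(tert-butyldimethylsilyloxy)-3,5-dimethoxyphenyl]vinyl}oxolane-3-carbaldehyde | COc1cc([C@H]2OC[C@@H](C(=C)c3cc(OC)c(O[Si](C)(C)C(C)(C)C)c(OC)c3)[C@@H]2C=O)ccc1O[Si](C)(C)C(C)(C)C
A3 | alternative 2 | 4-[2-(acetoxymethyl)-4-(4-acetoxy-3,5-dimethoxyphenyl)-3-diazo-1-methoxy-4-oxobutyl]-2-methoxyphenyl acetate (configuration as drawn) | COc1cc([C@@H](OC)[C@@H](COC(C)=O)C(=[N+]=[N-])C(=O)c2cc(OC)c(OC(C)=O)c(OC)c2)ccc1OC(C)=O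
A4 | alternative 2 | triacetate of 21 | COc1cc([C@H]2OC[C@@H](C(=O)c3cc(OC)c(OC(C)=O)c(OC)c3)[C@@H]2COC(C)=O)ccc1OC(C)=O
A5 | alternative 3 | methyl 6-[4-(benzyloxy)-3-methoxyphenyl]-2-oxo-3-oxabicyclo[3.1.0]hexane-1-carboxylate (ring-fusion centres as drawn, either epimer at the aryl-bearing carbon) | COc1cc(C2[C@H]3COC(=O)[C@@]23C(=O)OC)ccc1OCc1ccccc1
A6 | alternative 3 | formaldehyde | C=O
A7 | alternative 3 | methyl 4-[4-(benzyloxy)-3-methoxyphenyl]-8-oxo-3,7-dioxabicyclo[3.3.0]octane-1-carboxylate (cis-fused, exo aryl, configuration as drawn) | COc1cc([C@H]2OC[C@@]3(C(=O)OC)[C@@H]2COC3=O)ccc1OCc1ccccc1
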